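- In this flask, triple product cannot stand above what the partner can pay for once each substrate has taken two additions.

- ochre: substrate 0.40 M; partner 1 M; the very flask that is asked about, followed so far
- flask: substrate 0.40 M; partner 1.00 M; time 10 h

- ochre (time / h: substrate / %, mono adduct / %): 0.417: 24, 11; 0.833: 9, 5; 1.33: 6, 3; 1.50: 3, 1; 2.00: 0, 4; 2.50: 0, 1; 3.00: 0, 0

(each reading ± 1.5 percentage points)

- the substrate standing at 10 h, as a percentage of the substrate charged
- the mono adduct standing at 10 h, as a percentage of the substrate charged
- the bis adduct standing at 10 h, as a percentage of the substrate charged
- the triple product standing at 10 h, as a percentage of the substrate charged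

- what was read earlier has a scatter of 1.5 percentage points, one standard deviation
- a reading or a percentage of bis adduct counts all its forms, free or not
- a reading of substrate is of its free form alone

- Substrate and mono adduct are read at 0 % and 0 % by 3.00 h, so the large term of the partner balance is 0.800 M for two additions. The small term is the surplus 0.200 M, and the room ρ, this surplus as a percentage of the substrate charged, is 50.0 %.
- The upper bound on triple product in this flask is therefore ρ. The lower bound stays at nothing, as the readings are of substrate and mono adduct.
- This reckoning, taking bis adduct and triple product as the two end forms, brackets bis adduct between 50.0 % and 100 %.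
- The forecast puts substrate at 0 %, mono adduct at 0 %, bis adduct at 80 % and triple product at 20 %, inside that bracket, with the words “I guess modest conversion”.
- The flask gives substrate 0.0116 %, mono adduct 0.00659 %, bis adduct 5.49 % and triple product 22.9 %. Bis adduct lies 75 percentage points below the forecast and outside the bracket, while the other three agree with the forecast within the tolerance.

    substrate + partner → mono adduct + released group (k = 0.0940 M⁻¹ min⁻¹)
    partner + mono adduct → bis adduct + released group (k = 0.250 M⁻¹ min⁻¹)
    partner + bis adduct → triple product + released group (k = 0.0390 M⁻¹ min⁻¹)
    bis adduct ⇌ isomer of the product (K = 13.0, k = 1.10 min⁻¹)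
    substrate + bis adduct ⇌ idle adduct, settled at all times (K = 4.40 M⁻¹)
    partner → decomposition product (k = 7.30 × 10⁻⁵ min⁻¹)

- In this flask at 10.0 h, isomer of the product stands at 71.6 % against 5.49 % of bis adduct, a ratio of 13.0. The half-life of free bis adduct by the third step alone, other concentrations as charged, is 0.30 h, yet triple product has filled about half of ρ.
- In the neighbour flask charged with 0.10 M of substrate, ρ is 800 %, above the 100 % of the charge, so the bound there is the charge itself. That flask gives 70.0 % of triple product, with the substrate, its limiting reagent, at 0 %.

The data stem from a simulated flask on assumed constants; scatter was added.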